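In a one-step world, with the whole nucleophile charge free, the electrophile halves in 4.33 s. Our flask is different, since its nucleophile is charged protonated.

electrophile 2.0 mM; protonated nucleophile 1.30 equiv; protic impurity 0.600 mM; time 4.0 min

1. the equivalents of free base at which the part of the electrophile that has reacted at 4.0 min is just 70%

    electrophile + protic impurity → quenched substrate (k1 = 32.8 M⁻¹ s⁻¹)
    acid set free + free base ⇌ salt of the base (K2 = 3.0 × 10⁷ M⁻¹, k2 = 88.4 M⁻¹ s⁻¹)
    nucleophile + acid set free ⇌ protonated nucleophile, settled at all times (K3 = 4.2 × 10⁶ M⁻¹)
    acid set free → by-product carried off (k4 = 0.0181 s⁻¹)
    electrophile + nucleophile → acid set free + product (k5 = 61.5 M⁻¹ s⁻¹)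

We climb the time scales from the fastest. The proton balance is instant, and its symmetric case, [nucleophile] = [acid set free], is the zero of our scale: 0.0249 mM each. Next, free nucleophile meets the electrophile with a half-life of 5.64 s at the charge, shorter than the impurity's hold on the electrophile, 0.587 min. So we let free nucleophile and free acid follow the slower amounts, with their gains and losses in balance. Each coupling removes a nucleophile and adds an acid, and each drained acid frees a nucleophile, so D[acid set free] = 2k[electrophile][nucleophile], with D the drain constant (k of the base times [free base], plus the loss constant) and k the coupling constant. With the balance constant K, the coupling rate is √(k[electrophile][protonated nucleophile]D/(2K)).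

At the top rung stands the run. The impurity takes 0.600 mM within it, so coupling must supply 0.800 mM. We spread that evenly over the run and take [electrophile] at 1.00 mM, midway from what the impurity leaves to the target end, and [protonated nucleophile] at its midway value 2.20 mM. We then get 0.690 s⁻¹, the drain needed. It far exceeds the loss constant, so the base must carry it. Each coupling costs 2 acids, so the base loses about 1.60 mM and its midway level stands 0.800 mM below its charge. Our reckoning, with "reacted" meaning lost by either route, then gives 4.20 equiv.

The forecast says 3.9 equiv, less than our figure, with range 3 equiv to 5 equiv, citing “the slow removal of free acid by the base”. The simulation gives 4.59 equiv.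

In this flask, with the base at its charge less 0.800 mM, the drain reckons to 0.759 s⁻¹, above the drain needed, and at 1.58 min the forward step to the salt uses acid set free 41 times as fast as the loss to by-product. For the flask with twice the protonated nucleophile, all other amounts as they are, our rule with drain and [electrophile] held fixed estimates coupling at 1.13 mM, which with the impurity's share counts 86.6% of the electrophile as reacted, and that flask gives 82.0%.

The rate constants belong to no real substance.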